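all flasks: starting material 0.50 M

| flask | partner | remark | time |
|---|---|---|---|
| teal | 0.80 M | run made earlier |  |
| blue | 2.4 M | run made earlier |  |
| north-east | 1.00 M |  | 50 h |
| south-west | 3.00 M |  | 50 h |

| run | time / h | other mono adduct / % | starting material / % | isomer of the product / % | first product / % | double product / % |
|---|---|---|---|---|---|---|
| teal | 2.00 | 0 | 94 | 0 | 0 | 0 |
| teal | 4.00 | 0 | 93 | 0 | 10 | 1 |
| teal | 8.00 | 6 | 88 | 2 | 12 | 1 |
| teal | 12.0 | 4 | 76 | 7 | 12 | 4 |
| teal | 25.0 | 4 | 58 | 9 | 17 | 9 |
| blue | 2.00 | 1 | 86 | 0 | 11 | 0 |
| blue | 6.00 | 5 | 70 | 4 | 15 | 8 |
| blue | 12.0 | 5 | 46 | 4 | 15 | 21 |
| blue | 20.0 | 8 | 31 | 10 | 13 | 36 |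
| blue | 25.0 | 8 | 23 | 13 | 12 | 42 |

(each reading ± 2 percentage points)

* which of these there is most of at the end, counted by the starting material in it, north-east (first product / other mono adduct / starting material / isomer of the product / double product)
* which of these there is most of at the end, counted by the starting material in it, south-west (first product / other mono adduct / starting material / isomer of the product / double product)
* final amount of the leader among these, as a percentage of the starting material charged, in north-east
* final amount of the leader among these, as a percentage of the starting material charged, in south-west

- on the list of suspects stand: starting material + partner -> first product + by-product; starting material + partner -> other mono adduct + by-product; partner + first product -> double product + by-product; partner + other mono adduct -> double product + by-product; first product <-> isomer of the product; first product + by-product -> side product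

**Pairing constant.** Begin with the easy step: each starting material lost takes one partner at once, and a second one later if it goes on to double product. At the last reading of each run, count the partner spent: one per mono adduct or isomer of the product, two per double product. Divide the logarithm of the inverse fraction left by the time and by the mean of charged and end partner. Teal gives 0.0320 M⁻¹ h⁻¹ and blue 0.0279 M⁻¹ h⁻¹. Carry their mean, 0.0300 M⁻¹ h⁻¹, the pairing constant: the fractional loss of starting material per unit of partner and time.

**North-east bracket.** In north-east, let a be the fraction of starting material left and x the pairing constant times partner charge times time, here 1.50. Hold partner at its charge, the pseudo-first-order picture, and a falls to exp(−x), or 22.3%. The partner charge is twice the starting charge, so one partner per loss leaves partner at the fraction (one + a)/2 of its charge. Integrating gives a/(one + a) = half of exp(−x/2), which raises the floor to 31.0%. Two partners per loss at once leave partner at the fraction a, so the ceiling is one over (one + x), or 40.0%. Commit to the middle, 35.5%, and name starting material as leader, teal ending at 58% against 9% of double product.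

**South-west bracket.** Two partners per starting material still leave south-west 2.00 M, so with this constant a lies there between 1.12% and 4.99%. Blue reads 36% of double product against 31% of starting material at 20.0 h, so name double product for south-west.

**The forecast.** It gives starting material at 33% (28% to 39%) in north-east, a value inside the bracket, with the words “Starting material narrowly leads, but this is close”, and double product at 75% (66% to 84%) in south-west.

    starting material + partner → first product + by-product (k = 0.0260 M⁻¹ h⁻¹)
    starting material + partner → other mono adduct + by-product (k = 0.00280 M⁻¹ h⁻¹)
    partner + first product → double product + by-product (k = 0.0590 M⁻¹ h⁻¹)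
    partner + other mono adduct → double product + by-product (k = 3.10 × 10⁻⁴ M⁻¹ h⁻¹)
    first product ⇌ isomer of the product (K = 2.10, k = 0.0370 h⁻¹)
    first product + by-product → side product (k = 0.0340 M⁻¹ h⁻¹)

**The flask.** North-east ends with starting material ahead at 35.2%, inside the bracket, and south-west with double product ahead at 68.0%. North-east keeps 54% of its partner, a mean of 0.772 M, and the pairing constant then gives 31.4%, less than that flask holds. South-west read at 12.0 h keeps 84.7% of its partner, so its mean is 2.77 M. The same reckoning gives 36.9%, and that flask holds 38.7%.

The data stem from a simulated flask from invented constants, noise included.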